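(Readings and results are calculated with made-up constants; noise was put on by code.)

Product comes off the catalyst once per round, so we write the balance of the smallest charge in the flask: free catalyst, catalyst intermediate A, catalyst intermediate B and idle complex together always make up the catalyst charged, and the rate is that charge divided by the time of one round.

common to all: starting material 0.25 M; coupling partner 0.275 M; free catalyst 1.2 mM

| run | protic impurity | remark |
|---|---|---|
| violet | 0.025 M | the very flask that is asked about, followed so far |
| flask | 0.0250 M |  |

violet run (percent of the starting material charged)

| time / s | product / % | starting material / % |
|---|---|---|
| 10.0 | 22.5 | 76.6 |
| 20.0 | 39.3 | 60.1 |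
| 25.0 | 45.9 | 53.7 |
| 40.0 | 60.6 | 39.7 |
| 50.0 | 67.0 | 32.4 |

(standard deviation of a reading: 0.3 percentage points)

* factor on the rate of making product when 5.0% of the starting material are converted if free catalyst is charged twice over
* factor on the rate when 5.0% of the starting material are converted if free catalyst is charged at 6.0 mM instead

- the numbers in the tables scatter by 0.3 percentage points (one standard deviation)
- steps under discussion: starting material + free catalyst -> catalyst intermediate A; coupling partner + catalyst intermediate A <-> catalyst intermediate B; catalyst intermediate B <-> free catalyst + product; coupling partner + free catalyst <-> idle complex; coupling partner + protic impurity -> quenched reagent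
- no earlier run changes the charge of free catalyst; that part of a forecast is a guess

The violet run has the charge of the flask asked about, so it gives us the round time. Its first reading of starting material gives an apparent first-order constant of 0.0267 /s, and so, as a reading, a rate near 0.380 M/min at the conversion asked about. The catalyst charge over that rate is the turnover time, 0.190 s.

The violet run and a flask with twice its catalyst look nearly alike on paper, and we expect them to head for the same end. The catalyst, far less than the starting material, comes back each round, while c(coupling partner) less c(protic impurity) is 0.250 M, level with c(starting material) at 0.25 M. They should part in pace. Each catalyst step is first order in a catalyst form, and even 6.0 mM is 2.40% of the starting material, so we hold the turnover time at 0.190 s and reckon rates of 0.758 M/min and 1.89 M/min, which are factors of 2.00 and 5.00.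

The forecast says 2 and 4.9, the second a little below ours, on the ground that “the cycle's rate should scale with total catalyst”.

The simulation gives 2.00 and 5.01.

    starting material + free catalyst → catalyst intermediate A (k = 191 /M/s)
    coupling partner + catalyst intermediate A ⇌ catalyst intermediate B (K = 7.85 /M, k = 119 /M/s)
    catalyst intermediate B ⇌ free catalyst + product (K = 0.0555 M, k = 23.0 /s)
    coupling partner + free catalyst ⇌ idle complex, settled at all times (K = 11.0 /M)
    coupling partner + protic impurity → quenched reagent (k = 1.61 /M/s)

The flask with 1.2 mM makes product at 0.380 M/min at 0.0311 min, the moment when 5.0% of its starting material is converted. Carried to the flask with 6.0 mM, the turnover time of 0.190 s gives a rate of 1.89 M/min when that same conversion is reached there.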